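## The problem

The target 23 is a 2-O-alkylglycerol whose eight-carbon chain ends on C11 of a tetracyclo[6.4.0.0^2,7.0^3,6]dodecane. The core is a cyclohexane (ring A: C1, C8–C12) fused to a row of three cyclobutanes (ring B: C1, C2, C7, C8; ring C: C2, C3, C6, C7; ring D: C3–C6). All ring fusions are cis, ring A is anti to ring C across ring B, and ring B is anti to ring D across ring C. The six fusion centres C1, C2, C3, C6, C7 and C8 are therefore a question of relative configuration that suprafacial ring-forming steps with convex-face approach can answer.

Without the chain the hydrocarbon core is meso. The absolute configuration of 23 thus depends only on which of the enantiotopic carbons C10 and C11 carries the chain. The seventh centre, C11, must also place the chain cis to the C1–C2 and C8–C7 bonds, with H11 on the face of H1 and H8. It lies two bonds from the ring fusion, so substrate control is available but weak; this is the hardest stereochemical point.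

The glycerol part is symmetric and adds no stereocentre, but its 1,3-diol must stay masked while the chain is joined. The fused cyclobutanes rule out cationic chemistry next to the ladder, strong Lewis acids and hot late-metal conditions. The cyclobutene intermediates are volatile, and enediol derivatives of ring B are sensitive to air and moisture.

The key step is possible because the C2–C7 edge of ring B joins two carbons that each sit on a ring A fusion carbon (C2 on C1, C7 on C8) and are cis to one another. That is the relationship of the two ester carbons in a cis-cyclohexane-1,2-dicarboxylate. Ring B can therefore be closed by uniting two carbonyl carbons of like polarity, while a C10=C11 double bond in the diester keeps the meso symmetry and provides the later handle on ring A.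

## Retrosynthesis

**23 from 22.** No skeletal bond is cut. The 1,3-diol is traced to its isopropylidene acetal 22. The symmetric six-membered acetal arrives with the alcohol 17, withstands ylide and hydrogenation conditions, and leaves under aqueous acid mild enough for the ladder.

**22 from 21.** The C11–H bond is disconnected to the exocyclic alkene 21, so that C11 becomes a stereocentre by addition of hydrogen, not carbon. A reagent approaching ring A from the side of H1 and H8 then puts H11 on that side and the chain on the side of ring B, as 23 requires. Methods that bring the chain in as the incoming group from the open face (alkylation, conjugate addition, hydroboration with retentive coupling) would give the C11 epimer. Precursor 21 has one stereocentre fewer; the forward step needs face-selective hydrogenation without prior double-bond migration.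

**21 from 15 and 19.** The C11=C1′ double bond is cut to the ketone 15 and the phosphonium salt 19 (ylide 20). This splits the molecule into a twelve-carbon ladder ketone and the complete chain–glycerol piece. It is preferred to a late ether formation or a cut inside the chain because a carbonyl at C11 can be derived from ring A unsaturation. Ketone 15 has no substituent stereocentre at C11 and is chiral only through the position of its carbonyl. The forward reaction needs an unstabilised ylide to add to a ketone flanked by two methylenes; alkene geometry is irrelevant.

**19 from 18, and 18 from 16 and 17.** The C–P bond and the ether C–O bond are cut. Both forward steps are substitutions at primary carbon. The only requirements are monoalkylation of the dibromide 16 and acid-free handling of the acetal.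

**15 from 14, 13 and 12.** Only functional groups change. The carbonyl carbon of 15 is one of the two alkene carbons of the meso alkene 12, so the whole absolute configuration reduces to a choice between enantiotopic positions. That choice is made on the meso epoxide 13: removal of H9 in preference to H12 gives the allylic alcohol 14, and a redox isomerisation moves the oxidation level onto C11. Direct asymmetric hydroboration of 12 would be shorter, but an unstrained cis-disubstituted cyclohexene is poorly served by catalytic asymmetric hydroboration. The epoxide route relies on the best-studied desymmetrisation of cyclohexene oxides. It needs a single epoxide diastereomer and high selectivity between the two syn protons.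

**12 from 8 and 11.** The C2–C3 and C6–C7 bonds of ring C are cut in a [2+2] sense. Ring D comes in whole with cyclobutene 11, so two rings and four stereocentres are removed at once and a bicyclic meso diene 8 remains. A stepwise construction of rings C and D would be much longer. The forward reaction must pair two different cyclobutenes, leave the cyclohexene alone, and add to the face of ring B away from ring A.

**11 from 10 and 9.** Cyclobutene is a gas that is best made when needed. It is traced through the sulfonate 10 to cyclobutanol 9 by elimination.

**8 from 7, 6 and 4.** The C2=C7 double bond is traced to the cis-diol 6 through the thionocarbonate 7, and the diol to the enediol bis-silyl ether 4 through the acyloin 5. This is oxidation-level adjustment only. It is accepted because the ring-closing step delivers C2 and C7 at the enediol level and a cis-diol is deoxygenated stereospecifically to the alkene.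

**4 from 2 and 3 (key disconnection).** The C2–C7 bond is cut so that both carbons become ester carbonyls of the meso diester 2; the two silyl groups come from two molecules of 3. This removes ring B and leaves a monocyclic compound that already holds the cis relationship of C1 and C8 and the ring A alkene. The alternative of closing ring B by cycloaddition onto a cyclohexadiene would lose the meso alkene or need regiocontrol. The forward step is a reductive coupling of two carbons of the same polarity. It must outrun base-induced reactions of the diester and leave the isolated alkene untouched.

**2 from 1.** The two ester C–O bonds lead back to the bulk anhydride 1, which supplies the cis fusion and the alkene from a Diels–Alder reaction already carried out by the supplier.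

## Roads not taken

**Alternative 1:** The C10–C11 and C11–C12 bonds are cut. Ring A is contracted to a cyclopentanone, the meso ketone A1, and C11 with its whole chain comes from the primary diazoalkane A2. In the forward sense, Sc(OTf)3 with a chiral tris(oxazoline) ligand (trivalent scandium) would promote addition of A2 to the carbonyl and the 1,2-shift of one enantiotopic α-carbon with loss of N2, giving the ring-expanded ketone A3 with the chain on C11.

- Merits: one step brings in the chain, chooses between the enantiotopic sides and sets C11. It is the most convergent of the four plans.
- Weak points: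
  - In A3 the C11 centre is α to the C10 carbonyl and can epimerise. There is no thermodynamic preference to rely on, since both C11 epimers can place the chain equatorial.
  - Catalytic asymmetric ring expansion is established mainly for aryl-substituted diazo compounds with cyclobutanones and simple cyclohexanones. Here a long-chain alkyl diazoalkane and a meso bicyclic cyclopentanone would be needed, and the catalyst would have to control migrating carbon and C11 face at once.
  - A2 is a non-stabilised diazoalkane that must be prepared and handled in quantity.
  - The C10 carbonyl must then be removed, which costs steps and exposes the epimerisable centre to base or acid.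
- Comparison: alternative 1 is better in convergence and in step count after the ladder is built (one C–C forming step against five operations from 12 to 22). The chosen plan offsets this by using only established reaction classes, by fixing the position of the chain on ketone 15, which has no epimerisable stereocentre, and by setting C11 last with no carbonyl to remove.

**Alternative 2:** The C3–C6 bond is cut. Rings C and D are opened to a cyclohexa-1,3-diene fused to ring B, the chain-bearing diene A4. In the forward sense, cold irradiation (about 254–300 nm) would cause disrotatory four-electron closure to the ladderene A5, and hydrogenation would complete the core.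

- Merits: the closure is intramolecular, so no second alkene and no statistical pairing are involved. Both rings come from one chromophore, and the chain and C11 are in place before the strained rings exist.
- Weak points:
  - A4 contains a bicyclo[4.2.0]octa-2,4-diene, which equilibrates thermally with its ring-opened triene A6 by six-electron opening of the C2–C7 bond. It must be made and irradiated cold.
  - Excited cyclohexadienes prefer conrotatory opening to hexatrienes; closure to the bicyclohexene is usually a minor channel.
  - Closure must occur on the face anti to ring A.
  - A4 must already be enantiopure at C11 on a ring A with no meso symmetry to exploit, so the hardest stereochemical problem is moved earlier, not solved.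
- Comparison: alternative 2 is better in having no gaseous partner and no cross-cycloaddition, which is a real advantage over step 8 here. The chosen plan offsets this with a cycloaddition class that has been used to build ladderanes and with meso intermediates up to the desymmetrisation.

**Alternative 3:** The C8–C9 and C1–C12 bonds are cut. Ring A is removed as a diene, leaving the meso ladderene A7 (C1=C8) and buta-1,3-diene A8. In the forward sense, a Diels–Alder reaction at about 10 kbar below 60 °C would give A9, which is identical with 12.

- Merits: suprafacial addition to the convex face sets the cis fusion and the anti relationship in one step. There is no photochemistry with two competing alkenes. Everything after 12 would be unchanged.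
- Weak points:
  - A7 already contains rings B to D and is the real synthetic problem; it needs its own multi-step synthesis through strained bicyclic cyclobutenes.
  - An unactivated cyclobutene is a poor dienophile, hence the high-pressure equipment.
  - The temperature ceiling is set by thermal ring opening of the ladderene.
  - The diene oligomerises under pressure.
- Comparison: as a construction of ring A, alternative 3 is cleaner than attaching rings C and D by a cross photocycloaddition, and if A7 were at hand it would be the shorter way to 12. The chosen plan offsets this by taking rings A and B from a bulk anhydride in two steps and needing only ordinary glassware and a UV lamp.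

Key step: step 2

Assumption: the sense of the chiral lithium amide rearrangement is taken from cyclohexene oxide, where the (S)-proline-derived amide leaves oxygen on the carbon that becomes an (S)-carbinol; if the fused ladder reverses this, or if step 9 gives mainly the other meso epoxide, the (R)-diamine is used and nothing else changes.

Remark: ring atoms of compounds 12–23 carry the numbers C1–C12 defined above; the bicyclo[4.2.0]octene compounds 4–8 carry their own numbering (fusion carbons C1 and C6).

## Route

Step 1
Reactants: 1 cis-1,2,3,6-tetrahydrophthalic anhydride
Product: 2 dimethyl cis-cyclohex-4-ene-1,2-dicarboxylate (meso)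
Conditions: MeOH, H2SO4 (cat.), reflux
Reagents that add atoms: methanol, CO
Why: Acid-catalysed methanolysis of the anhydride followed by Fischer esterification of the half-ester; the α-centres are not enolised under these conditions, so the cis (meso) relationship is retained.

Step 2
Reactants: 2 dimethyl cis-cyclohex-4-ene-1,2-dicarboxylate; 3 chlorotrimethylsilane
Product: 4 cis-7,8-bis(trimethylsilyloxy)bicyclo[4.2.0]octa-3,7-diene
Conditions: Na (dispersion, 4.4 equiv), Me3SiCl (4.4 equiv), toluene, reflux, N2; filtration under N2, distillation at reduced pressure
Reagents that add atoms: chlorotrimethylsilane, C[Si](C)(C)Cl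
Why: Rühlmann–Bloomfield acyloin coupling: sodium gives one electron to each ester carbonyl, and the two ketyl radical anions, two carbons of the same polarity held cis on neighbouring ring carbons, combine to form C2–C7. Loss of two methoxides gives the fused cyclobutane-1,2-dione, which takes up two more electrons to the enediolate; two molecules of 3 then silylate it, one on each oxygen, so that 4 carries two trimethylsilyl groups, and two further molecules of 3 take up the methoxide. The closest known reaction type is this same Me3SiCl-trapped acyloin condensation of succinates and cis-cyclohexane-1,2-dicarboxylates to 1,2-bis(silyloxy)cyclobutenes. Ring B closes as a four-membered ring by radical–radical combination of two exocyclic carbonyl carbons, a closure outside the ring-size rules of polar cyclisations and helped by the cis-1,2 arrangement that keeps the two carbons within bonding distance. No stereocentre is formed, since C2 and C7 end as sp2 carbons; the cis fusion at C1 and C8 is carried in from 2. The step needs coupling to win over base-induced reactions of the diester, which for a 1,2-diester are epimerisation to the trans isomer (unable to close a cis-fused four-membered ring), intermolecular Claisen condensation and methoxide cleavage of the strained dione (a Dieckmann closure would need a three-membered ring and is no threat); Me3SiCl secures this by removing every methoxide as MeOSiMe3. The isolated double bond that becomes C10=C11 is not reduced by sodium in an aprotic medium, so the meso alkene survives for the later steps.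

Step 3
Reactants: 4 cis-7,8-bis(trimethylsilyloxy)bicyclo[4.2.0]octa-3,7-diene
Product: 6 meso cis-bicyclo[4.2.0]oct-3-ene-7,8-diol (both hydroxyls on the concave face), via 8-hydroxy-cis-bicyclo[4.2.0]oct-3-en-7-one 5 (not isolated)
Conditions: degassed MeOH, rt; then NaBH4, 0 °C
Reagents that add atoms: none
Why: Methanolysis of the silyl enol ethers frees the 2-hydroxycyclobutanone 5, which is reduced in the same flask before it can oxidise or ring-contract. The proton that creates the carbinol centre and the hydride both enter from the convex face (that of H1 and H6), so both hydroxyls should end on the concave face, cis to each other (substrate-controlled reduction of an α-hydroxy ketone).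

Step 4
Reactants: 6 meso cis-bicyclo[4.2.0]oct-3-ene-7,8-diol
Product: 7 cyclic thionocarbonate of 6
Conditions: 1,1'-thiocarbonyldiimidazole, toluene, 80 °C
Reagents that add atoms: 1,1'-thiocarbonyldiimidazole, S=C(n1ccnc1)n1ccnc1
Why: First stage of the Corey–Winter olefination; a cis-1,2-diol on a four-membered ring closes readily to the five-membered thionocarbonate.

Step 5
Reactants: 7 cyclic thionocarbonate of 6
Product: 8 cis-bicyclo[4.2.0]octa-3,7-diene
Conditions: 1,3-dimethyl-2-phenyl-1,3,2-diazaphospholidine (3 equiv), neat, 40–60 °C; product distilled at reduced pressure into a cold trap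
Reagents that add atoms: none
Why: Corey–Winter olefination in the Corey–Hopkins variant: the phosphorus reagent removes sulfur and the resulting 1,3-dioxolan-2-ylidene loses CO2 by stereospecific syn cycloreversion. The low temperature spares the cyclobutene, which is volatile enough to be distilled from the high-boiling reagent.

Step 6
Reactants: 9 cyclobutanol
Product: 10 cyclobutyl 4-methylbenzenesulfonate
Conditions: TsCl, pyridine, 0 °C → rt
Reagents that add atoms: 4-methylbenzenesulfonyl chloride, Cc1ccc(cc1)S(Cl)(=O)=O
Why: Sulfonylation of a secondary alcohol; no skeletal change.

Step 7
Reactants: 10 cyclobutyl 4-methylbenzenesulfonate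
Product: 11 cyclobutene
Conditions: KOtBu, DMSO, 70 °C; gas swept into a trap at −78 °C
Reagents that add atoms: none
Why: E2 elimination of cyclobutyl tosylate with tert-butoxide in DMSO is the standard preparation of cyclobutene; the gas leaves the basic medium as it forms.

Step 8
Reactants: 8 cis-bicyclo[4.2.0]octa-3,7-diene; 11 cyclobutene
Product: 12 meso cis,anti,cis,anti,cis-tetracyclo[6.4.0.0^2,7.0^3,6]dodec-10-ene
Conditions: (CuOTf)2·C6H6 (5 mol %), 11 (10 equiv), Et2O, hν (254 nm, quartz), −10 °C, sealed vessel
Reagents that add atoms: none
Why: Copper-catalysed [2+2] photocycloaddition (Salomon–Kochi type): CuOTf (monovalent copper) binds the two strained cyclobutene double bonds in preference to the unstrained cyclohexene, and excitation of the bis(alkene) complex forms C2–C3 and C6–C7. Cyclobutene adds to the face of ring B opposite ring A and with its CH2CH2 bridge turned away from ring B, which should give the cis,anti,cis,anti,cis ladder and sets C2, C3, C6 and C7 relative to C1 and C8; the excess of 11 channels 8 into the cross adduct.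

Step 9
Reactants: 12 meso tetracyclo[6.4.0.0^2,7.0^3,6]dodec-10-ene
Product: 13 meso 10,11-epoxide of 12 (oxygen on the face of H1 and H8)
Conditions: mCPBA, CH2Cl2, 0 °C; NaHCO3 (aq) wash
Reagents that add atoms: 3-chloroperbenzoic acid, O=C(OO)c1cccc(Cl)c1
Why: Prilezhaev epoxidation with concerted syn oxygen transfer from the face of ring A that carries H1 and H8, away from ring B. Either meso epoxide would serve, but it must be a single diastereomer, because the two would send the carbonyl to opposite enantiotopic positions in step 10; a minor isomer is removed by chromatography.

Step 10
Reactants: 13 meso 10,11-epoxide of 12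
Product: 14 (11S)-tetracyclo[6.4.0.0^2,7.0^3,6]dodec-9-en-11-ol (hydroxyl on the face of H1 and H8)
Conditions: (S)-2-(pyrrolidin-1-ylmethyl)pyrrolidine (20 mol %), LDA (2 equiv), DBU (6 equiv), THF, 0 °C → rt; NH4Cl (aq)
Reagents that add atoms: none
Why: Enantioselective base-promoted rearrangement of a meso epoxide to an allylic alcohol: the chiral lithium amide, bound to the epoxide oxygen, removes one of the two enantiotopic syn protons (H9 in preference to H12) in a cyclic transition state, so C10–O breaks and the oxygen stays on C11. This choice between C9 and C12 fixes the absolute configuration of the whole route; the carbinol configuration follows from the epoxide face and is not needed later.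

Step 11
Reactants: 14 (11S)-tetracyclo[6.4.0.0^2,7.0^3,6]dodec-9-en-11-ol
Product: 15 tetracyclo[6.4.0.0^2,7.0^3,6]dodecan-11-one (single enantiomer)
Conditions: Ru(η5-C5Ph5)(CO)2Cl (2 mol %), KOtBu (5 mol %), toluene, rt → 50 °C
Reagents that add atoms: none
Why: Ruthenium-catalysed redox isomerisation of a secondary allylic alcohol: the ruthenium alkoxide undergoes β-hydride elimination to an enone–hydride complex, the hydride returns to C9 and the enolate is protonated by the next alcohol. The carbonyl ends on C11 and cannot migrate, so enantiomeric purity rests only on its position; the ring-fusion centres are not α to the ketone.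

Step 12
Reactants: 16 1,8-dibromooctane; 17 2,2-dimethyl-1,3-dioxan-5-ol
Product: 18 5-(8-bromooctyloxy)-2,2-dimethyl-1,3-dioxane
Conditions: NaH, 16 (4 equiv), DMF, 0 °C → rt
Reagents that add atoms: none
Why: Williamson ether synthesis at a primary bromide; the excess of the dibromide suppresses the bis-ether and is recovered by distillation.

Step 13
Reactants: 18 5-(8-bromooctyloxy)-2,2-dimethyl-1,3-dioxane
Product: 19 [8-(2,2-dimethyl-1,3-dioxan-5-yloxy)octyl]triphenylphosphonium bromide
Conditions: PPh3, MeCN, reflux
Reagents that add atoms: triphenylphosphine, c1ccc(cc1)P(c1ccccc1)c1ccccc1
Why: SN2 quaternisation of triphenylphosphine by a primary bromide; the acetal is inert under these neutral conditions.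

Step 14
Reactants: 15 tetracyclo[6.4.0.0^2,7.0^3,6]dodecan-11-one; 19 [8-(2,2-dimethyl-1,3-dioxan-5-yloxy)octyl]triphenylphosphonium bromide
Product: 21 5-[8-(tetracyclo[6.4.0.0^2,7.0^3,6]dodecan-11-ylidene)octyloxy]-2,2-dimethyl-1,3-dioxane (both alkene isomers), via phosphorus ylide 20 (not isolated)
Conditions: 19 (1.5 equiv), NaHMDS (1.45 equiv), THF, 0 °C; then 15, 0 → 50 °C
Reagents that add atoms: none
Why: Wittig olefination of a cyclohexanone-type ketone with an unstabilised ylide forms C11=C1′; the two alkene isomers converge in step 15, and enolisation of 15 creates no stereochemical risk because both α-carbons are methylenes.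

Step 15
Reactants: 21 5-[8-(tetracyclo[6.4.0.0^2,7.0^3,6]dodecan-11-ylidene)octyloxy]-2,2-dimethyl-1,3-dioxane
Product: 22 5-[8-(tetracyclo[6.4.0.0^2,7.0^3,6]dodecan-11-yl)octyloxy]-2,2-dimethyl-1,3-dioxane (chain cis to C1–C2 and C8–C7)
Conditions: H2 (1 atm), PtO2, EtOAc, rt
Reagents that add atoms: none
Why: Heterogeneous syn-hydrogenation: the catalyst surface approaches the exocyclic alkene from the face of ring A that carries H1 and H8, the other face being screened by ring B and its inward hydrogens H2 and H7, so H11 is delivered cis to H1 and H8 and the chain ends cis to the C1–C2 and C8–C7 bonds (substrate control by the ring fusion). Platinum is preferred to palladium because it causes less double-bond migration before reduction; the neutral solvent spares the acetal.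

Step 16
Reactants: 22 5-[8-(tetracyclo[6.4.0.0^2,7.0^3,6]dodecan-11-yl)octyloxy]-2,2-dimethyl-1,3-dioxane
Product: 23 2-[8-(tetracyclo[6.4.0.0^2,7.0^3,6]dodecan-11-yl)octyloxy]propane-1,3-diol (CNP0193334.1)
Conditions: AcOH/H2O (4:1), 40 °C
Reagents that add atoms: none
Why: Acid hydrolysis of an isopropylidene acetal; saturated cyclobutanes and the dialkyl ether are inert to dilute aqueous acid at this temperature.

## Compound list

1 | cis-1,2,3,6-tetrahydrophthalic anhydride (meso) | O=C1OC(=O)[C@H]2CC=CC[C@@H]12 | starting material
2 | dimethyl cis-cyclohex-4-ene-1,2-dicarboxylate (meso) | COC(=O)[C@H]1CC=CC[C@H]1C(=O)OC | intermediate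
3 | chlorotrimethylsilane | C[Si](C)(C)Cl | starting material
4 | cis-7,8-bis(trimethylsilyloxy)bicyclo[4.2.0]octa-3,7-diene (meso) | C[Si](C)(C)OC1=C(O[Si](C)(C)C)[C@H]2CC=CC[C@@H]12 | intermediate
5 | 8-hydroxy-cis-bicyclo[4.2.0]oct-3-en-7-one, hydroxyl on the concave face (racemic, one enantiomer drawn) | O[C@H]1C(=O)[C@H]2CC=CC[C@@H]12 | intermediate (not isolated)
6 | meso cis-bicyclo[4.2.0]oct-3-ene-7,8-diol, hydroxyls cis to each other and trans to H1 and H6 | O[C@H]1[C@@H](O)[C@H]2CC=CC[C@@H]12 | intermediate
7 | cyclic thionocarbonate of 6 | S=C1O[C@H]2[C@@H](O1)[C@H]3CC=CC[C@@H]23 | intermediate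
8 | cis-bicyclo[4.2.0]octa-3,7-diene (meso) | C1=C[C@H]2CC=CC[C@@H]12 | intermediate
9 | cyclobutanol | OC1CCC1 | starting material
10 | cyclobutyl 4-methylbenzenesulfonate | Cc1ccc(cc1)S(=O)(=O)OC1CCC1 | intermediate
11 | cyclobutene | C1=CCC1 | intermediate
12 | meso tetracyclo[6.4.0.0^2,7.0^3,6]dodec-10-ene, all fusions cis, ring A anti to ring C, ring B anti to ring D | C1=CC[C@@H]2[C@H](C1)[C@H]1[C@@H]3CC[C@@H]3[C@@H]21 | intermediate
13 | meso 10,11-epoxide of 12, oxygen on the face of ring A that carries H1 and H8 | O1[C@@H]2C[C@@H]3[C@H](C[C@H]12)[C@H]1[C@@H]4CC[C@@H]4[C@@H]31 | intermediate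
14 | (11S)-tetracyclo[6.4.0.0^2,7.0^3,6]dodec-9-en-11-ol, hydroxyl on the face of H1 and H8, ladder as in 12 | O[C@@H]1C=C[C@@H]2[C@H](C1)[C@H]1[C@@H]3CC[C@@H]3[C@@H]21 | intermediate
15 | tetracyclo[6.4.0.0^2,7.0^3,6]dodecan-11-one, ladder as in 12, enantiomer defined by the carbonyl position | O=C1CC[C@@H]2[C@H](C1)[C@H]1[C@@H]3CC[C@@H]3[C@@H]21 | intermediate
16 | 1,8-dibromooctane | BrCCCCCCCCBr | starting material
17 | 2,2-dimethyl-1,3-dioxan-5-ol | CC1(C)OCC(O)CO1 | starting material
18 | 5-(8-bromooctyloxy)-2,2-dimethyl-1,3-dioxane | CC1(C)OCC(CO1)OCCCCCCCCBr | intermediate
19 | [8-(2,2-dimethyl-1,3-dioxan-5-yloxy)octyl]triphenylphosphonium bromide | [Br-].CC1(C)OCC(CO1)OCCCCCCCC[P+](c1ccccc1)(c1ccccc1)c1ccccc1 | intermediate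
20 | [8-(2,2-dimethyl-1,3-dioxan-5-yloxy)octylidene]triphenylphosphorane | CC1(C)OCC(CO1)OCCCCCCCC=P(c1ccccc1)(c1ccccc1)c1ccccc1 | intermediate (not isolated)
21 | 5-[8-(tetracyclo[6.4.0.0^2,7.0^3,6]dodecan-11-ylidene)octyloxy]-2,2-dimethyl-1,3-dioxane, both alkene isomers, ladder as in 12 | CC1(C)OCC(CO1)OCCCCCCCC=C1CC[C@@H]2[C@H](C1)[C@H]1[C@@H]3CC[C@@H]3[C@@H]21 | intermediate
22 | 5-[8-(tetracyclo[6.4.0.0^2,7.0^3,6]dodecan-11-yl)octyloxy]-2,2-dimethyl-1,3-dioxane, chain cis to the C1–C2 and C8–C7 bonds | CC1(C)OCC(CO1)OCCCCCCCC[C@H]1CC[C@@H]2[C@H](C1)[C@H]1[C@@H]3CC[C@@H]3[C@@H]21 | intermediate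
23 | 2-[8-(tetracyclo[6.4.0.0^2,7.0^3,6]dodecan-11-yl)octyloxy]propane-1,3-diol (CNP0193334.1) | OCC(CO)OCCCCCCCC[C@H]1CC[C@@H]2[C@H](C1)[C@H]1[C@@H]3CC[C@@H]3[C@@H]21 | target

## Step count and least certain steps

Total step count: 16. Longest linear sequence: 12 steps (steps 1, 2, 3, 4, 5, 8, 9, 10, 11, 14, 15, 16, from 1 to 23).

**Step 2 (key step).** The likeliest failure is that base-induced processes outrun ketyl coupling when methoxide is not trapped fast enough (epimerisation of the cis diester, Claisen-type condensation), together with loss of the moisture- and air-sensitive product during isolation. The fallback keeps the C2–C7 bond formation but changes the carbonyl oxidation level. It sets out from 2: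

- LiAlH4 reduction gives cis-cyclohex-4-ene-1,2-diyldimethanol F1.
- Swern oxidation (iPr2NEt, −78 °C, to limit epimerisation) gives cis-cyclohex-4-ene-1,2-dicarbaldehyde F2.
- SmI2 in THF couples the two aldehyde ketyls (intramolecular pinacol coupling). The samarium-bridged oxygens should take the open convex face, which would give the convex-face cis-bicyclo[4.2.0]oct-3-ene-7,8-diol F3, a diastereomer of 6.
- Thiocarbonyldiimidazole, as in step 4, gives its cyclic thionocarbonate F4.
- The diazaphospholidine reagent of step 5 gives 8, where the route is rejoined.

Should the pinacol coupling place the hydroxyls on the concave face instead, the diol is 6 itself and the route is rejoined there.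

**Step 8.** The likeliest failure is statistical pairing in the copper complex, so that homodimerisation of either cyclobutene and loss of the volatile partners erode the cross adduct. Slow copper-mediated reaction at the cyclohexene and incomplete anti selectivity are further risks. The fallback replaces the cross-coupling by a chromophore-selective cycloaddition and a second ring closure of the key-step type. It sets out from 8:

- Acetophenone-sensitised [2+2] photocycloaddition of maleic anhydride to the cyclobutene gives the cis,anti,cis anhydride F5 (rings A, B and C, anhydride on C3 and C6).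
- Acid methanolysis gives the dimethyl ester F6.
- Sodium and Me3SiCl in toluene close ring D as the bis(trimethylsilyloxy)cyclobutene F7.
- Methanolysis with in-situ NaBH4 reduction gives the 4,5-diol F8.
- Thiocarbonyldiimidazole gives the thionocarbonate F9.
- The diazaphospholidine reagent gives tetracyclo[6.4.0.0^2,7.0^3,6]dodeca-4,10-diene F10.
- Diimide (from potassium azodicarboxylate and acetic acid), which reduces the strained cyclobutene much faster than the cyclohexene, returns the route to 12.

This fallback is long, and any adduct formed at the cyclohexene would be a constitutional isomer to be separated.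

**Step 15.** The likeliest failure is poor facial selectivity in the delivery of hydrogen. C11 is two bonds from the ring fusion, and the two accessible conformers of ring A expose different faces. Double-bond migration before reduction could add to this, and the resulting C11 epimers of a long-chain ether would be hard to separate. The fallback sets C11 by hydroboration and joins the chain by sp3–sp3 coupling. It sets out from 15:

- Methylenation with Ph3P=CH2 gives 11-methylenetetracyclo[6.4.0.0^2,7.0^3,6]dodecane F11.
- Hydroboration with the bulky 9-BBN from the face of H1 and H8, then alkaline H2O2, gives (tetracyclo[6.4.0.0^2,7.0^3,6]dodecan-11-yl)methanol F12 with the hydroxymethyl group cis to ring B. This is a compact polar compound, from which a C11 epimer can be removed by chromatography or by crystallisation of an ester.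
- TsCl in pyridine gives the tosylate F13.
- The seven-carbon bromide 5-(7-bromoheptyloxy)-2,2-dimethyl-1,3-dioxane F14 is made from 1,7-dibromoheptane and 17 as in step 12 and converted with magnesium into the Grignard reagent F15.
- Coupling of F15 with F13 under Li2CuCl4 catalysis gives 22, where the route is rejoined.

**Step 10.** The likeliest failure is insufficient discrimination between the enantiotopic syn protons, because the fused ladder changes the shape of the epoxide relative to cyclohexene oxide, or competing deprotonation by achiral LDA. The fallback is a desymmetrisation by nucleophilic ring opening. It sets out from 13: benzoic acid with the chiral complex [N,N′-bis(3,5-di-tert-butylsalicylidene)-1,2-cyclohexanediaminato]cobalt (divalent cobalt, oxidised in air to the trivalent cobalt benzoate) opens the epoxide at C10 and gives the trans 10-benzoyloxy-11-ol F16. Dess–Martin oxidation gives the 10-benzoyloxy-11-ketone F17, and SmI2 removes the α-acyloxy group. The route is rejoined at 15, and step 11 is no longer needed.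

**Step 5.** The likeliest failure is sluggish fragmentation to a strained alkene and loss of the volatile diene during isolation. In addition, any trans-diol carried from step 3 cannot form the cyclic thionocarbonate in step 4. The fallback is a reductive elimination that accepts either diol configuration. It sets out from 6: MsCl and Et3N give the bis(methanesulfonate) F18 (drawn for the cis-diol; a trans portion reacts likewise), and sodium naphthalenide in THF at low temperature gives 8, where the route is rejoined.

**Step 11.** The likeliest failure is stalling of the catalytic hydride shuttle on a cyclic disubstituted allylic alcohol, or competing base-induced reactions of the enone intermediate. The fallback is reduction followed by oxidation. It sets out from 14: H2 over Pd/C gives the saturated alcohol tetracyclo[6.4.0.0^2,7.0^3,6]dodecan-11-ol F19, and Dess–Martin periodinane gives 15, where the route is rejoined.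

## Further compounds

F1 | step 2 | cis-cyclohex-4-ene-1,2-diyldimethanol | OC[C@H]1CC=CC[C@H]1CO
F2 | step 2 | cis-cyclohex-4-ene-1,2-dicarbaldehyde | O=C[C@H]1CC=CC[C@H]1C=O
F3 | step 2 | meso cis-bicyclo[4.2.0]oct-3-ene-7,8-diol, hydroxyls cis to each other and cis to H1 and H6 (convex face) | O[C@@H]1[C@H](O)[C@H]2CC=CC[C@@H]12
F4 | step 2 | cyclic thionocarbonate of F3 | S=C1O[C@@H]2[C@H](O1)[C@H]3CC=CC[C@@H]23
F5 | step 8 | cis,anti,cis anhydride of rings A, B and C (tetracyclo[6.4.0.0^2,7.0^3,6]dodecane numbering: anhydride carbonyls on C3 and C6, C10=C11 alkene) | C1=CC[C@@H]2[C@H](C1)[C@H]1[C@@H]3C(=O)OC(=O)[C@@H]3[C@@H]21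
F6 | step 8 | dimethyl ester from F5 (ester groups cis on C3 and C6) | C1=CC[C@@H]2[C@H](C1)[C@H]1[C@H](C(=O)OC)[C@H](C(=O)OC)[C@@H]21
F7 | step 8 | 4,5-bis(trimethylsilyloxy)tetracyclo[6.4.0.0^2,7.0^3,6]dodeca-4,10-diene | C1=CC[C@@H]2[C@H](C1)[C@H]1[C@@H]3C(O[Si](C)(C)C)=C(O[Si](C)(C)C)[C@@H]3[C@@H]21
F8 | step 8 | tetracyclo[6.4.0.0^2,7.0^3,6]dodec-10-ene-4,5-diol, hydroxyls cis and trans to H3 and H6 | C1=CC[C@@H]2[C@H](C1)[C@H]1[C@@H]3[C@H](O)[C@H](O)[C@@H]3[C@@H]21
F9 | step 8 | cyclic thionocarbonate of F8 | C1=CC[C@@H]2[C@H](C1)[C@H]1[C@@H]3[C@@H]4OC(=S)O[C@@H]4[C@@H]3[C@@H]21
F10 | step 8 | tetracyclo[6.4.0.0^2,7.0^3,6]dodeca-4,10-diene | C1=CC[C@@H]2[C@H](C1)[C@H]1[C@@H]3C=C[C@@H]3[C@@H]21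
F11 | step 15 | 11-methylenetetracyclo[6.4.0.0^2,7.0^3,6]dodecane | C=C1CC[C@@H]2[C@H](C1)[C@H]1[C@@H]3CC[C@@H]3[C@@H]21
F12 | step 15 | (tetracyclo[6.4.0.0^2,7.0^3,6]dodecan-11-yl)methanol, CH2OH cis to ring B | OC[C@H]1CC[C@@H]2[C@H](C1)[C@H]1[C@@H]3CC[C@@H]3[C@@H]21
F13 | step 15 | 4-methylbenzenesulfonate of F12 | Cc1ccc(cc1)S(=O)(=O)OC[C@H]1CC[C@@H]2[C@H](C1)[C@H]1[C@@H]3CC[C@@H]3[C@@H]21
F14 | step 15 | 5-(7-bromoheptyloxy)-2,2-dimethyl-1,3-dioxane | CC1(C)OCC(CO1)OCCCCCCCBr
F15 | step 15 | [7-(2,2-dimethyl-1,3-dioxan-5-yloxy)heptyl]magnesium bromide | CC1(C)OCC(CO1)OCCCCCCC[Mg]Br
F16 | step 10 | trans-10-benzoyloxytetracyclo[6.4.0.0^2,7.0^3,6]dodecan-11-ol (OH on the face of H1 and H8, benzoate on the face of ring B) | O[C@@H]1[C@@H](OC(=O)c5ccccc5)C[C@@H]2[C@H](C1)[C@H]1[C@@H]3CC[C@@H]3[C@@H]21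
F17 | step 10 | 10-benzoyloxytetracyclo[6.4.0.0^2,7.0^3,6]dodecan-11-one | O=C1[C@@H](OC(=O)c5ccccc5)C[C@@H]2[C@H](C1)[C@H]1[C@@H]3CC[C@@H]3[C@@H]21
F18 | step 5 | bis(methanesulfonate) of 6 | CS(=O)(=O)O[C@H]1[C@@H](OS(C)(=O)=O)[C@H]2CC=CC[C@@H]12
F19 | step 11 | tetracyclo[6.4.0.0^2,7.0^3,6]dodecan-11-ol (OH on the face of H1 and H8) | O[C@@H]1CC[C@@H]2[C@H](C1)[C@H]1[C@@H]3CC[C@@H]3[C@@H]21
A1 | alternative 1 | meso tetracyclo[6.3.0.0^2,7.0^3,6]undecan-10-one | O=C1C[C@@H]2[C@H](C1)[C@H]1[C@@H]3CC[C@@H]3[C@@H]21
A2 | alternative 1 | 5-(9-diazononyloxy)-2,2-dimethyl-1,3-dioxane | [N-]=[N+]=CCCCCCCCCOC1COC(C)(C)OC1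
A3 | alternative 1 | C10 ketone of the complete skeleton with the glyceryl-acetonide chain on C11 | CC1(C)OCC(CO1)OCCCCCCCC[C@H]1C(=O)C[C@@H]2[C@H](C1)[C@H]1[C@@H]3CC[C@@H]3[C@@H]21
A4 | alternative 2 | chain-bearing tricyclic cyclohexa-1,3-diene (C3=C4–C5=C6), TIPS ether | CC(C)[Si](C(C)C)(C(C)C)OCCCCCCCC[C@H]1CC[C@@H]2[C@H](C1)[C@H]1C=CC=C[C@@H]21
A5 | alternative 2 | TIPS ether of the C4=C5 ladderene | CC(C)[Si](C(C)C)(C(C)C)OCCCCCCCC[C@H]1CC[C@@H]2[C@H](C1)[C@H]1[C@@H]3C=C[C@@H]3[C@@H]21
A6 | alternative 2 | ring-opened cyclooctatriene valence isomer of A4 | CC(C)[Si](C(C)C)(C(C)C)OCCCCCCCC[C@H]1CC[C@@H]2[C@H](C1)C=CC=CC=C2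
A7 | alternative 3 | meso anti-tricyclo[4.2.0.0^2,5]oct-7-ene | C1=C[C@H]2[C@@H]3CC[C@@H]3[C@@H]12
A8 | alternative 3 | buta-1,3-diene | C=CC=C
A9 | alternative 3 | meso cyclohexene-fused ladderane (identical with 12) | C1=CC[C@@H]2[C@H](C1)[C@H]1[C@@H]3CC[C@@H]3[C@@H]21
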